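C7–C8 (Claisen), C4a–C8a (conjugate addition) and O2–C1 (lactone) are cut first, opening both rings to dimethyl malonate and an acyclic ynedione; this is then cut at C3–C4 (acetaldehyde), C4a≡C4 (one-carbon homologation of an aldehyde), C7–CH3 and last at C5–CH3.
C5, the only stereocentre, is quaternary and carries CH3, the farnesyl C1′ methylene, the C6 ketone carbon and C4a of the pyranone ring; these arms map onto the γ-carbon of an E-allylic phosphate bearing the chain and an ester (future C4a), and the transposed vinyl group is the C6–C7 precursor.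
Forward, farnesyl bromide is joined to a stabilised ylide, Wittig reaction and phosphorylation give the allylic phosphate, SN2′ methylation builds C5, the vinyl group becomes the ethyl ketone and the ester becomes the alkynyl methyl ketone.
In the last operation the pyranone ring (C1, O2, C3, C4, C4a, C8a) closes first and the carbocycle (C4a, C5, C6, C7, C8, C8a) second.
C5 is set by a chiral copper catalyst acting on the geometrically pure E-alkene; the chain alkenes come unchanged from (2E,6E)-farnesyl bromide, and C5 has no hydrogen, so it cannot epimerise later.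

Key step: step 4

Remarks: farnesyl means (2E,6E)-3,7,11-trimethyldodeca-2,6,10-trien-1-yl, and target atoms carry isochromene numbers. Assumption: the antipode of the chiral ligand that gives (R)-10 is used in step 4, and the carbinol centres formed in steps 7 and 10 are carried as epimer mixtures because step 11 oxidises both.

Step 1
Reactants: 1 (2E,6E)-farnesyl bromide; 2 tert-butyl (triphenylphosphoranylidene)acetate
Product: 4 tert-butyl 2-farnesyl-2-(triphenylphosphoranylidene)acetate, via phosphonium bromide 3 (not isolated)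
Conditions: EtOAc, 70 °C; then 1 M NaOH, CH2Cl2, rt
Reagents that add atoms: none
Why: C-alkylation of a stabilised phosphorus ylide, in which the ylide carbon displaces the primary allylic bromide in SN2 fashion without touching the chain alkenes and aqueous hydroxide then deprotonates the phosphonium salt to the α-substituted stabilised ylide.

Step 2
Reactants: 4 tert-butyl 2-farnesyl-2-(triphenylphosphoranylidene)acetate; 5 glycolaldehyde dimer (1,4-dioxane-2,5-diol)
Product: 7 tert-butyl (2E)-2-farnesyl-4-hydroxybut-2-enoate, via glycolaldehyde 6 (not isolated)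
Conditions: THF, 65 °C
Reagents that add atoms: none
Why: Wittig olefination with an α-substituted ester-stabilised ylide, which should react with the glycolaldehyde released from its dimer to give the E-trisubstituted enoate (CH2OH trans to the ester, cis to the farnesyl CH2), any Z isomer being removed by chromatography at this stage.

Step 3
Reactants: 7 tert-butyl (2E)-2-farnesyl-4-hydroxybut-2-enoate
Product: 8 tert-butyl (2E)-4-(diethoxyphosphoryloxy)-2-farnesylbut-2-enoate
Conditions: ClP(O)(OEt)2, Et3N, DMAP (cat.), CH2Cl2, 0 °C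
Reagents that add atoms: diethyl chlorophosphate, CCOP(=O)(Cl)OCC
Why: Phosphorylation of a primary allylic alcohol with a dialkyl chlorophosphate under amine base and nucleophilic catalysis installs the leaving group without disturbing the enoate geometry.

Step 4
Reactants: 8 tert-butyl (2E)-4-(diethoxyphosphoryloxy)-2-farnesylbut-2-enoate; 9 dimethylzinc
Product: 10 tert-butyl (2R)-2-farnesyl-2-methylbut-3-enoate
Conditions: (CuOTf)2·C6H6 (5 mol %), chiral amino-acid-based pyridyl Schiff-base ligand (10 mol %), Me2Zn (3 equiv), THF, −15 °C; aq. NH4Cl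
Reagents that add atoms: none
Why: Me2Zn transmetalates to the ligand-bound monovalent copper triflate, and the resulting chiral methylcopper species binds the electron-poor alkene of 8 and adds at the γ-carbon (the ester-bearing carbon, future C5) anti to the departing phosphate, giving a trivalent σ-allyl copper intermediate whose reductive elimination forms the C5–CH3 bond and leaves the transposed vinyl group. The closest known reaction type is the copper-catalysed enantioselective allylic alkylation of γ,γ-disubstituted allylic phosphates, among them 2-alkyl-4-phosphoryloxybut-2-enoates, with dialkylzinc reagents. No ring is closed. The one new stereocentre (R in 10, S at C5 of the target because the ester and vinyl arms exchange priority later) is set by the chiral ligand on copper, which selects one π-face of the trisubstituted alkene. The step needs SN2′ rather than SN2 or conjugate-addition regiochemistry, which the phosphate leaving group, the soft copper nucleophile and the bulky tert-butyl ester should secure. It also needs a geometrically pure substrate, provided by the E-selective Wittig step, so that the farnesyl CH2 and the ester are told apart by alkene geometry.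

Step 5
Reactants: 10 tert-butyl (2R)-2-farnesyl-2-methylbut-3-enoate
Product: 11 tert-butyl (2R)-2-farnesyl-2-methyl-3-oxobutanoate
Conditions: PdCl2[2-(4,5-dihydro-1,3-oxazol-2-yl)quinoline] (5 mol %), AgSbF6 (12 mol %), aq. t-BuOOH, CH2Cl2, 0 °C → rt
Reagents that add atoms: tert-butyl hydroperoxide, CC(C)(C)OO
Why: Wacker–Tsuji oxidation in its tert-butyl hydroperoxide-mediated form, in which the cationic quinoline–oxazoline complex of divalent palladium should bind only the monosubstituted vinyl group, deliver oxygen to its internal carbon to give the methyl ketone, leave no free site for the ester chelation that would favour the aldehyde, and ignore the three trisubstituted chain alkenes.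

Step 6
Reactants: 11 tert-butyl (2R)-2-farnesyl-2-methyl-3-oxobutanoate
Product: 12 tert-butyl (2R)-2-farnesyl-2-methyl-3-oxopentanoate
Conditions: LiN(i-Pr)2, THF, −78 °C; MeI, −78 → −40 °C
Reagents that add atoms: iodomethane, CI
Why: Kinetic enolate alkylation, in which the acetyl methyl group holds the only enolisable hydrogens of 11 (the other α-carbon is quaternary), so a single lithium enolate forms and is C-methylated by iodomethane to the ethyl ketone with no risk to the stereocentre.

Step 7
Reactants: 12 tert-butyl (2R)-2-farnesyl-2-methyl-3-oxopentanoate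
Product: 13 (2S,3RS)-2-farnesyl-2-methylpentane-1,3-diol
Conditions: LiAlH4, THF, 0 → 40 °C; aq. NaOH work-up
Reagents that add atoms: none
Why: Hydride reduction with LiAlH4 takes the ketone to the carbinol and the tert-butyl ester to the primary alcohol while the isolated alkenes are inert, and the new carbinol centre forms as a mixture that step 11 erases.

Step 8
Reactants: 13 (2S,3RS)-2-farnesyl-2-methylpentane-1,3-diol
Product: 14 (2R,3RS)-2-farnesyl-3-hydroxy-2-methylpentanal
Conditions: TEMPO (cat.), PhI(OAc)2, CH2Cl2, rt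
Reagents that add atoms: none
Why: Oxoammonium (TEMPO) oxidation with PhI(OAc)2 as terminal oxidant is selective for the primary over the hindered secondary alcohol, stops at the aldehyde, and cannot give a lactol because the two oxygens stand in a 1,3-relationship.

Step 9
Reactants: 14 (2R,3RS)-2-farnesyl-3-hydroxy-2-methylpentanal
Product: 15 (3RS,4S)-4-farnesyl-4-methylhex-5-yn-3-ol
Conditions: dimethyl (1-diazo-2-oxopropyl)phosphonate, K2CO3, MeOH, 0 °C
Reagents that add atoms: dimethyl (1-diazo-2-oxopropyl)phosphonate, CC(=O)C(=[N+]=[N-])P(=O)(OC)OC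
Why: Ohira–Bestmann variant of the Seyferth–Gilbert homologation, in which the diazophosphonate anion released by methanolysis converts the non-enolisable aldehyde into the terminal alkyne by olefination, loss of N2 and 1,2-hydrogen shift, the low temperature keeping retro-aldol cleavage of the β-hydroxy aldehyde slower than homologation.

Step 10
Reactants: 15 (3RS,4S)-4-farnesyl-4-methylhex-5-yn-3-ol; 16 acetaldehyde
Product: 17 (2RS,5S,6RS)-5-farnesyl-5-methyloct-3-yne-2,6-diol
Conditions: n-BuLi (2.2 equiv), THF, −78 °C; MeCHO, −78 → 0 °C; aq. NH4Cl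
Reagents that add atoms: none
Why: Two equivalents of n-BuLi give the lithium alkoxide–lithium acetylide, whose acetylide carbon adds to acetaldehyde (1,2-addition of an alkynyl anion to an aldehyde) to furnish the propargylic alcohol, its configuration being irrelevant.

Step 11
Reactants: 17 (2RS,5S,6RS)-5-farnesyl-5-methyloct-3-yne-2,6-diol
Product: 18 (5S)-5-farnesyl-5-methyloct-3-yne-2,6-dione
Conditions: Dess–Martin periodinane (3 equiv), pyridine, CH2Cl2, 0 °C → rt
Reagents that add atoms: none
Why: Dess–Martin oxidation converts both secondary alcohols to ketones under buffered, non-acidic conditions that spare the chain alkenes and the base-sensitive ynone, and C5 of the resulting ynedione has no α-hydrogen to lose.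

Step 12
Reactants: 18 (5S)-5-farnesyl-5-methyloct-3-yne-2,6-dione; 19 dimethyl malonate
Product: 22 (5S)-5-farnesyl-8-hydroxy-3,5,7-trimethyl-1H-isochromene-1,6(5H)-dione, via Michael adduct 20 (not isolated), via pyranone ester 21 (not isolated)
Conditions: dimethyl malonate (1.2 equiv), KOt-Bu (1.1 equiv), THF, 0 °C → rt; then KOt-Bu (1.5 equiv), 0 °C → rt; 1 M HCl
Reagents that add atoms: none
Why: Malonate conjugate addition to the ynone places the malonate carbon (C8a) on C4a, the only acceptor position because the C6 ketone is insulated by quaternary C5, the dienolate oxygen on C3 then lactonises onto one ester to close the 2-pyranone (the established ynone–malonate pyranone synthesis), and the added tert-butoxide enolises C7 of the ethyl ketone for a Dieckmann-type Claisen closure onto the remaining ester that is driven by deprotonation of the acidic enolised 1,3-diketone.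

Compound list
1 | (2E,6E)-farnesyl bromide | CC(C)=CCC/C(C)=C/CC/C(C)=C/CBr | starting material
2 | tert-butyl (triphenylphosphoranylidene)acetate | CC(C)(C)OC(=O)C=P(c1ccccc1)(c1ccccc1)c1ccccc1 | starting material
3 | (1-tert-butoxy-1-oxo-2-farnesylethan-2-yl)triphenylphosphonium bromide (racemic) | CC(C)=CCC/C(C)=C/CC/C(C)=C/CC(C(=O)OC(C)(C)C)[P+](c1ccccc1)(c1ccccc1)c1ccccc1.[Br-] | intermediate
4 | tert-butyl 2-farnesyl-2-(triphenylphosphoranylidene)acetate | CC(C)=CCC/C(C)=C/CC/C(C)=C/CC(C(=O)OC(C)(C)C)=P(c1ccccc1)(c1ccccc1)c1ccccc1 | intermediate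
5 | glycolaldehyde dimer (1,4-dioxane-2,5-diol) | OC1COC(O)CO1 | starting material
6 | glycolaldehyde | OCC=O | intermediate
7 | tert-butyl (2E)-2-farnesyl-4-hydroxybut-2-enoate | CC(C)=CCC/C(C)=C/CC/C(C)=C/C/C(C(=O)OC(C)(C)C)=C\CO | intermediate
8 | tert-butyl (2E)-4-(diethoxyphosphoryloxy)-2-farnesylbut-2-enoate | CC(C)=CCC/C(C)=C/CC/C(C)=C/C/C(C(=O)OC(C)(C)C)=C\COP(=O)(OCC)OCC | intermediate
9 | dimethylzinc | C[Zn]C | starting material
10 | tert-butyl (2R)-2-farnesyl-2-methylbut-3-enoate | CC(C)=CCC/C(C)=C/CC/C(C)=C/C[C@](C)(C=C)C(=O)OC(C)(C)C | intermediate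
11 | tert-butyl (2R)-2-farnesyl-2-methyl-3-oxobutanoate | CC(C)=CCC/C(C)=C/CC/C(C)=C/C[C@](C)(C(C)=O)C(=O)OC(C)(C)C | intermediate
12 | tert-butyl (2R)-2-farnesyl-2-methyl-3-oxopentanoate | CC(C)=CCC/C(C)=C/CC/C(C)=C/C[C@](C)(C(=O)CC)C(=O)OC(C)(C)C | intermediate
13 | (2S,3RS)-2-farnesyl-2-methylpentane-1,3-diol | CC(C)=CCC/C(C)=C/CC/C(C)=C/C[C@](C)(C(O)CC)CO | intermediate
14 | (2R,3RS)-2-farnesyl-3-hydroxy-2-methylpentanal | CC(C)=CCC/C(C)=C/CC/C(C)=C/C[C@](C)(C(O)CC)C=O | intermediate
15 | (3RS,4S)-4-farnesyl-4-methylhex-5-yn-3-ol | CC(C)=CCC/C(C)=C/CC/C(C)=C/C[C@](C)(C(O)CC)C#C | intermediate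
16 | acetaldehyde | CC=O | starting material
17 | (2RS,5S,6RS)-5-farnesyl-5-methyloct-3-yne-2,6-diol | CC(C)=CCC/C(C)=C/CC/C(C)=C/C[C@](C)(C(O)CC)C#CC(C)O | intermediate
18 | (5S)-5-farnesyl-5-methyloct-3-yne-2,6-dione | CC(C)=CCC/C(C)=C/CC/C(C)=C/C[C@](C)(C(=O)CC)C#CC(C)=O | intermediate
19 | dimethyl malonate | COC(=O)CC(=O)OC | starting material
20 | dimethyl 2-[(2S)-2-farnesyl-2-methyl-3-oxo-1-(2-oxopropylidene)pentyl]malonate (alkene geometry mobile) | CC(C)=CCC/C(C)=C/CC/C(C)=C/C[C@](C)(C(=O)CC)C(=CC(C)=O)C(C(=O)OC)C(=O)OC | intermediate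
21 | methyl 4-[(1S)-1-farnesyl-1-methyl-2-oxobutyl]-6-methyl-2-oxo-2H-pyran-3-carboxylate | CC(C)=CCC/C(C)=C/CC/C(C)=C/C[C@](C)(C(=O)CC)c1cc(C)oc(=O)c1C(=O)OC | intermediate
22 | (5S)-5-farnesyl-8-hydroxy-3,5,7-trimethyl-1H-isochromene-1,6(5H)-dione | CC(C)=CCC/C(C)=C/CC/C(C)=C/C[C@]1(C)C(=O)C(C)=C(O)c2c1cc(C)oc2=O | target

Total step count: 12. Longest linear sequence: 12 steps, from farnesyl bromide 1 to target 22.

Steps most likely to fail

Step 5. Oxygen may be delivered to the terminal instead of the internal vinyl carbon (aldehyde formation assisted by the neighbouring ester and the quaternary carbon), or turnover may stall at the hindered alkene. The fallback replaces palladium by a hydroxyl-tethered silicon delivery; it sets out from 10 and returns at 13. Reduction of 10 with LiAlH4 would give the homoallylic alcohol (2R)-2-farnesyl-2-methylbut-3-en-1-ol F1. Warming with (HMe2Si)2NH would give the hydridosilyl ether [(2R)-2-farnesyl-2-methylbut-3-enyloxy]dimethylsilane F2. Pt2[(Me2SiCH=CH2)2O]3 would then effect intramolecular 5-exo hydrosilylation, which places silicon on the internal vinyl carbon, to give the oxasilolane (3RS,4S)-4-farnesyl-2,2,3,4-tetramethyl-1-oxa-2-silacyclopentane F3. Tamao–Fleming oxidation (H2O2, KF, KHCO3, THF/MeOH) would give (2S,3RS)-2-farnesyl-2-methylbutane-1,3-diol F4. TBSCl and imidazole would protect the primary alcohol as (2RS,3S)-4-(tert-butyldimethylsilyloxy)-3-farnesyl-3-methylbutan-2-ol F5, and Dess–Martin oxidation would give the methyl ketone (3S)-4-(tert-butyldimethylsilyloxy)-3-farnesyl-3-methylbutan-2-one F6. LiN(i-Pr)2 and MeI would give the ethyl ketone (2S)-1-(tert-butyldimethylsilyloxy)-2-farnesyl-2-methylpentan-3-one F7, LiAlH4 would give (2S,3RS)-1-(tert-butyldimethylsilyloxy)-2-farnesyl-2-methylpentan-3-ol F8, and HF·pyridine would release diol 13.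

Step 12. Conjugate addition at the alkyne carbon next to the quaternary centre may be slow, and the methoxide released during the Claisen closure may open the pyranone or cleave the propanoyl group from C5. The fallback uses a smaller, more acidic nucleophile and a ring closure that releases no alkoxide; it sets out from 18 and returns at 22. Methyl cyanoacetate with KOt-Bu in THF would add to the ynone to give the adduct methyl (3S)-2-cyano-3-farnesyl-3-methyl-4-oxo-2-(2-oxopropylidene... in full, methyl 2-cyano-2-[(2S)-2-farnesyl-2-methyl-3-oxo-1-(2-oxopropylidene)pentyl]acetate F9, which would lactonise through its ester to 4-[(1S)-1-farnesyl-1-methyl-2-oxobutyl]-6-methyl-2-oxo-2H-pyran-3-carbonitrile F10. LiN(SiMe3)2 in THF would enolise C7, and Thorpe-type addition to the nitrile would give the enaminone (5S)-8-amino-5-farnesyl-3,5,7-trimethyl-1H-isochromene-1,6(5H)-dione F11. Mild aqueous HCl in THF would hydrolyse the vinylogous amide to 22.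

Step 9. Base-mediated retro-aldol fragmentation of the β-hydroxy aldehyde may compete with homologation, cleaving the C5–C6 bond and destroying or scrambling the quaternary centre. The fallback blocks the carbinol oxygen; it sets out from 13 and returns at 15. Et3SiCl and imidazole would give the bis-silyl ether (2S,3RS)-2-farnesyl-2-methyl-1,3-bis(triethylsilyloxy)pentane F12. Swern conditions ((COCl)2, DMSO, then Et3N) would cleave and oxidise only the primary silyl ether to (2R,3RS)-2-farnesyl-2-methyl-3-(triethylsilyloxy)pentanal F13, which has no free alkoxide and no α-hydrogen. The Ohira–Bestmann reaction would give (3RS,4S)-4-farnesyl-4-methyl-3-(triethylsilyloxy)hex-5-yne F14, and PPTS in MeOH would release 15.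

Further compounds
F1 | step 5 | (2R)-2-farnesyl-2-methylbut-3-en-1-ol | CC(C)=CCC/C(C)=C/CC/C(C)=C/C[C@](C)(C=C)CO
F2 | step 5 | [(2R)-2-farnesyl-2-methylbut-3-enyloxy]dimethylsilane | CC(C)=CCC/C(C)=C/CC/C(C)=C/C[C@](C)(C=C)CO[SiH](C)C
F3 | step 5 | (3RS,4S)-4-farnesyl-2,2,3,4-tetramethyl-1-oxa-2-silacyclopentane | CC(C)=CCC/C(C)=C/CC/C(C)=C/C[C@@]1(C)CO[Si](C)(C)C1C
F4 | step 5 | (2S,3RS)-2-farnesyl-2-methylbutane-1,3-diol | CC(C)=CCC/C(C)=C/CC/C(C)=C/C[C@](C)(C(C)O)CO
F5 | step 5 | (2RS,3S)-4-(tert-butyldimethylsilyloxy)-3-farnesyl-3-methylbutan-2-ol | CC(C)=CCC/C(C)=C/CC/C(C)=C/C[C@](C)(C(C)O)CO[Si](C)(C)C(C)(C)C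
F6 | step 5 | (3S)-4-(tert-butyldimethylsilyloxy)-3-farnesyl-3-methylbutan-2-one | CC(C)=CCC/C(C)=C/CC/C(C)=C/C[C@](C)(C(C)=O)CO[Si](C)(C)C(C)(C)C
F7 | step 5 | (2S)-1-(tert-butyldimethylsilyloxy)-2-farnesyl-2-methylpentan-3-one | CC(C)=CCC/C(C)=C/CC/C(C)=C/C[C@](C)(C(=O)CC)CO[Si](C)(C)C(C)(C)C
F8 | step 5 | (2S,3RS)-1-(tert-butyldimethylsilyloxy)-2-farnesyl-2-methylpentan-3-ol | CC(C)=CCC/C(C)=C/CC/C(C)=C/C[C@](C)(C(O)CC)CO[Si](C)(C)C(C)(C)C
F9 | step 12 | methyl 2-cyano-2-[(2S)-2-farnesyl-2-methyl-3-oxo-1-(2-oxopropylidene)pentyl]acetate | CC(C)=CCC/C(C)=C/CC/C(C)=C/C[C@](C)(C(=O)CC)C(=CC(C)=O)C(C#N)C(=O)OC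
F10 | step 12 | 4-[(1S)-1-farnesyl-1-methyl-2-oxobutyl]-6-methyl-2-oxo-2H-pyran-3-carbonitrile | CC(C)=CCC/C(C)=C/CC/C(C)=C/C[C@](C)(C(=O)CC)c1cc(C)oc(=O)c1C#N
F11 | step 12 | (5S)-8-amino-5-farnesyl-3,5,7-trimethyl-1H-isochromene-1,6(5H)-dione | CC(C)=CCC/C(C)=C/CC/C(C)=C/C[C@]1(C)C(=O)C(C)=C(N)c2c1cc(C)oc2=O
F12 | step 9 | (2S,3RS)-2-farnesyl-2-methyl-1,3-bis(triethylsilyloxy)pentane | CC(C)=CCC/C(C)=C/CC/C(C)=C/C[C@](C)(C(CC)O[Si](CC)(CC)CC)CO[Si](CC)(CC)CC
F13 | step 9 | (2R,3RS)-2-farnesyl-2-methyl-3-(triethylsilyloxy)pentanal | CC(C)=CCC/C(C)=C/CC/C(C)=C/C[C@](C)(C(CC)O[Si](CC)(CC)CC)C=O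
F14 | step 9 | (3RS,4S)-4-farnesyl-4-methyl-3-(triethylsilyloxy)hex-5-yne | CC(C)=CCC/C(C)=C/CC/C(C)=C/C[C@](C)(C(CC)O[Si](CC)(CC)CC)C#C
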